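**Plan**
- Numbering (furo[3,4-c]furan-1-one): ring A is the lactone (C1, O2, C3, C3a, C6a), ring B the tetrahydrofuran (C3a, C4, O5, C6, C6a). In the target H3, H3a, H6 and H6a are all cis, so both aryl groups are endo.
- Retrosynthesis, in order: three phenol O–Si bonds; C1=O back to a methyl acetal; C6–C6a and O5–C6 together (oxocarbenium/enol ether annulation of a dihydrofuryl alcohol with the catechol aldehyde acetal); C3–C3a of ring A (carbene C–H insertion); the enol ether chain back to a benzylic alcohol and methyl but-2-ynoate.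
- Enabling feature: C3 is a benzylic CH bonded to ring oxygen O2 and to an electron-rich aryl group. When C1=C6a is a Z enol ether, this C–H lies 1,5 to C3a, where the C4 carboxyl can stabilise a diazo/carbene carbon.
- Forward: ring A closes first, as a cis-2-aryl-2,3-dihydrofuran, by the C3–C3a bond; ring B closes second onto the enol ether; C1 is then oxidised and the phenols are freed.
- Stereochemistry: C3 and C3a (cis, absolute) from the chiral dirhodium carboxylate; C6a from the forced cis ring fusion; C6 (endo aryl) from the kinetically controlled oxocarbenium closure.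

Key step: step 6

Remark: the sense of induction of Rh2(R-PTTL)4 (PTTL = N-phthaloyl-tert-leucinate) in step 6 is assumed by analogy with benzo-fused cases; if it proves opposite, Rh2(S-PTTL)4 is used and nothing else changes.
Remark: the configuration at the acetal/lactol carbon C1 of 15, 16 and 17 is left open (exo expected for 16 and 17); that centre becomes the carbonyl carbon in step 12.
Abbreviations: TBS = tert-butyldimethylsilyl; Ar = 4-(TBSO)-3,5-dimethoxyphenyl; Ar′ = 3,4-bis(TBSO)phenyl.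

**Route**

Step 1
Reactants: 1 4-hydroxy-3,5-dimethoxybenzaldehyde (syringaldehyde)
Product: 2 4-(TBSO)-3,5-dimethoxybenzaldehyde
Conditions: TBSCl (1.2 equiv), imidazole (2.5 equiv), DMF, rt
Reagents that add atoms: tert-butyldimethylsilyl chloride, CC(C)(C)[Si](C)(C)Cl
Why: Silyl ether protection of the phenol under imidazole catalysis masks the acidic OH for the base, carbene and Lewis-acid steps.

Step 2
Reactants: 2 4-(TBSO)-3,5-dimethoxybenzaldehyde
Product: 3 [4-(TBSO)-3,5-dimethoxyphenyl]methanol (ArCH2OH)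
Conditions: NaBH4, MeOH/THF, 0 °C
Reagents that add atoms: none
Why: Borohydride reduction of the aryl aldehyde should give the benzylic alcohol without touching the hindered aryl silyl ether.

Step 3
Reactants: 3 ArCH2OH; 4 methyl but-2-ynoate
Product: 5 methyl (E)-4-(ArCH2O)but-2-enoate
Conditions: PPh3 (10 mol %), AcOH (20 mol %), toluene, 90 °C
Reagents that add atoms: none
Why: Phosphine-catalysed γ-umpolung addition of an alcohol to a 2-alkynoate: PPh3 adds to 4, proton shifts give a vinylphosphonium that takes up the alkoxide at C4 and releases the E enoate.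

Step 4
Reactants: 5 methyl (E)-4-(ArCH2O)but-2-enoate
Product: 7 methyl (Z)-4-(ArCH2O)but-3-enoate, via lithium dienolate 6 (not isolated)
Conditions: LiN(i-Pr)2 (1.15 equiv), HMPA, THF, −78 °C; then AcOH, −78 °C
Reagents that add atoms: none
Why: Kinetic deconjugation of an enoate: γ-deprotonation gives dienolate 6, in which the γ-alkoxy group prefers the cisoid position (syn effect), so α-protonation at low temperature should leave the Z enol ether.

Step 5
Reactants: 7 methyl (Z)-4-(ArCH2O)but-3-enoate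
Product: 8 methyl (Z)-2-diazo-4-(ArCH2O)but-3-enoate
Conditions: 4-acetamidobenzenesulfonyl azide (1.3 equiv), DBU (1.5 equiv), MeCN, 0 °C, dark; used at once
Reagents that add atoms: 4-acetamidobenzenesulfonyl azide, CC(=O)Nc1ccc(cc1)S(=O)(=O)N=[N+]=[N-]
Why: Regitz diazo transfer to the methylene activated by the ester and the vinyl group, the usual entry to vinyl diazoacetates; the Z enol ether geometry should be retained.

Step 6
Reactants: 8 methyl (Z)-2-diazo-4-(ArCH2O)but-3-enoate
Product: 10 methyl (2S,3R)-2-Ar-2,3-dihydrofuran-3-carboxylate (aryl and ester cis), via rhodium carbenoid 9 (not isolated)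
Conditions: Rh2(R-PTTL)4 (1 mol %), toluene, 4 Å MS, −60 → −30 °C, slow addition of 8
Reagents that add atoms: none
Why: Proposed new method: loss of N2 from 8 at the dirhodium carboxylate gives the donor/acceptor carbenoid 9, whose carbene carbon lies 1,5 to the benzylic C–H next to the ether oxygen because the enol ether is Z; hydride-like transfer of that hydrogen to the carbene carbon with concurrent C–C bonding (three-centre transition state) forms the C2–C3 bond of the dihydrofuran (C3–C3a of the target) and frees the catalyst. The closest known reaction type is the enantioselective intramolecular C–H insertion of aryl diazoacetates into benzylic ether C–H bonds, which gives cis-2-aryl-2,3-dihydrobenzofuran-3-carboxylates; here the benzo ring is replaced by the Z enol ether C=C. The five-membered ring closes by 1,5-insertion, the carbene carbon bonding to the C–H carbon through a six-centre array that includes the migrating hydrogen. The cis relation of aryl and ester should follow from the compact insertion transition state, and equally from the stepwise limit, in which hydride transfer gives an O-benzylidene oxonium/ester enolate (a vinylogous carbonyl ylide) that closes by disrotatory six-electron electrocyclisation to the cis ring; the absolute configuration of both centres is set by the chiral carboxylate ligands. The step needs insertion to outrun 1,5-cyclisation of the vinyl diazo unit to a pyrazole, cyclopropene formation and attack on the aryl ring: the Z geometry holds the O–CH2Ar group over the carbene, the C–H bond is activated by the ether oxygen and the electron-rich ring, there is no sp3 C–H next to the carbene for a 1,2-shift, and 8 is added slowly at low temperature.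

Step 7
Reactants: 10 methyl (2S,3R)-2-Ar-2,3-dihydrofuran-3-carboxylate
Product: 11 [(2S,3S)-2-Ar-2,3-dihydrofuran-3-yl]methanol (cis)
Conditions: i-Bu2AlH (2.5 equiv), CH2Cl2, −78 → 0 °C; aq. potassium sodium tartrate work-up
Reagents that add atoms: none
Why: Aluminium hydride reduction of the ester; no base is present, so the allylic centre next to the ester should not epimerise and the enol ether is inert.

Step 8
Reactants: 12 3,4-dihydroxybenzaldehyde
Product: 13 3,4-bis(TBSO)benzaldehyde (Ar′CHO)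
Conditions: TBSCl (2.4 equiv), imidazole (5 equiv), DMF, rt
Reagents that add atoms: tert-butyldimethylsilyl chloride, CC(C)(C)[Si](C)(C)Cl
Why: Silyl ether protection of both catechol hydroxyls under imidazole catalysis.

Step 9
Reactants: 13 Ar′CHO
Product: 14 Ar′CH(OMe)2 (dimethyl acetal)
Conditions: HC(OMe)3 (3 equiv), pyridinium p-toluenesulfonate (5 mol %), CH2Cl2/MeOH, rt
Reagents that add atoms: trimethyl orthoformate, COC(OC)OC
Why: Acid-catalysed acetalisation with the orthoformate as methoxy source and water scavenger; aryl silyl ethers tolerate the weak acid.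

Step 10
Reactants: 11 [(2S,3S)-2-Ar-2,3-dihydrofuran-3-yl]methanol; 14 Ar′CH(OMe)2
Product: 16 (3S,3aS,6S,6aR)-6-Ar′-3-Ar-1-methoxytetrahydro-1H,3H-furo[3,4-c]furan (C1 epimers), via mixed acetal 15 (not isolated)
Conditions: Me3SiOTf (0.2 equiv), CH2Cl2, 4 Å MS, −78 → −40 °C; Et3N quench at −78 °C
Reagents that add atoms: none
Why: Prins-type oxocarbenium/enol ether cyclisation: transacetalisation gives 15, loss of methoxide gives the O-alkyl benzylidene oxocarbenium ion, C4 of the enol ether attacks it (five-membered ring B, necessarily cis-fused, which sets C6a) and methanol caps the ring oxocarbenium at C1; under kinetic control the aryl group at C6 should end up endo, the selectivity relied on for this class of cis-dihydrofuryl alcohols.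

Step 11
Reactants: 16 bicyclic methyl acetal
Product: 17 (3S,3aS,6S,6aR)-6-Ar′-3-Ar-tetrahydro-1H,3H-furo[3,4-c]furan-1-ol (lactol, C1 epimers)
Conditions: AcOH/H2O/THF (3:1:1), 50 °C
Reagents that add atoms: water, O
Why: Mild acid hydrolysis of the cyclic methyl acetal; acetal ionisation should be much faster than ionisation of the two benzylic C–O bonds.

Step 12
Reactants: 17 lactol
Product: 18 (3S,3aS,6S,6aR)-6-Ar′-3-Ar-tetrahydro-1H,3H-furo[3,4-c]furan-1-one
Conditions: (n-Pr4N)RuO4 (5 mol %), N-methylmorpholine N-oxide (1.5 equiv), 4 Å MS, CH2Cl2, rt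
Reagents that add atoms: none
Why: Ley–Griffith oxidation of a lactol to the γ-lactone under neutral conditions; no stereocentre is touched.

Step 13
Reactants: 18 tris-silyl lactone
Product: 19 (3S,3aS,6S,6aR)-6-(3,4-dihydroxyphenyl)-3-(4-hydroxy-3,5-dimethoxyphenyl)tetrahydro-1H,3H-furo[3,4-c]furan-1-one (target)
Conditions: n-Bu4NF (3.3 equiv), AcOH (3.5 equiv), THF, 0 °C
Reagents that add atoms: none
Why: Fluoride cleavage of the three aryl silyl ethers; acetic acid buffering keeps the phenols protonated so that a para-phenoxide cannot expel the lactone carboxylate at C3.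

**Compound list**
1 | 4-hydroxy-3,5-dimethoxybenzaldehyde | COc1cc(C=O)cc(OC)c1O | starting material
2 | 4-(TBSO)-3,5-dimethoxybenzaldehyde | COc1cc(C=O)cc(OC)c1O[Si](C)(C)C(C)(C)C | intermediate
3 | [4-(TBSO)-3,5-dimethoxyphenyl]methanol | COc1cc(CO)cc(OC)c1O[Si](C)(C)C(C)(C)C | intermediate
4 | methyl but-2-ynoate | CC#CC(=O)OC | starting material
5 | methyl (E)-4-{[4-(TBSO)-3,5-dimethoxyphenyl]methoxy}but-2-enoate | COC(=O)/C=C/COCc1cc(OC)c(O[Si](C)(C)C(C)(C)C)c(OC)c1 | intermediate
6 | lithium dienolate of 5 (3Z) | [Li+].COC([O-])=C/C=C\OCc1cc(OC)c(O[Si](C)(C)C(C)(C)C)c(OC)c1 | intermediate (not isolated)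
7 | methyl (Z)-4-{[4-(TBSO)-3,5-dimethoxyphenyl]methoxy}but-3-enoate | COC(=O)C/C=C\OCc1cc(OC)c(O[Si](C)(C)C(C)(C)C)c(OC)c1 | intermediate
8 | methyl (Z)-2-diazo-4-{[4-(TBSO)-3,5-dimethoxyphenyl]methoxy}but-3-enoate | COC(=O)C(=[N+]=[N-])/C=C\OCc1cc(OC)c(O[Si](C)(C)C(C)(C)C)c(OC)c1 | intermediate
9 | rhodium carbenoid of 8 (carbene carbon on one Rh of the Rh2(R-PTTL)4 core; ligands not drawn) | COC(=O)C(=[Rh])/C=C\OCc1cc(OC)c(O[Si](C)(C)C(C)(C)C)c(OC)c1 | intermediate (not isolated)
10 | methyl (2S,3R)-2-[4-(TBSO)-3,5-dimethoxyphenyl]-2,3-dihydrofuran-3-carboxylate | COC(=O)[C@@H]1C=CO[C@@H]1c2cc(OC)c(O[Si](C)(C)C(C)(C)C)c(OC)c2 | intermediate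
11 | {(2S,3S)-2-[4-(TBSO)-3,5-dimethoxyphenyl]-2,3-dihydrofuran-3-yl}methanol | OC[C@@H]1C=CO[C@@H]1c2cc(OC)c(O[Si](C)(C)C(C)(C)C)c(OC)c2 | intermediate
12 | 3,4-dihydroxybenzaldehyde | O=Cc1ccc(O)c(O)c1 | starting material
13 | 3,4-bis(TBSO)benzaldehyde | O=Cc1ccc(O[Si](C)(C)C(C)(C)C)c(O[Si](C)(C)C(C)(C)C)c1 | intermediate
14 | 4-(dimethoxymethyl)-1,2-bis(TBSO)benzene | COC(OC)c1ccc(O[Si](C)(C)C(C)(C)C)c(O[Si](C)(C)C(C)(C)C)c1 | intermediate
15 | mixed methyl acetal of 13 with alcohol 11 (acetal carbon epimers) | COC(OC[C@@H]1C=CO[C@@H]1c2cc(OC)c(O[Si](C)(C)C(C)(C)C)c(OC)c2)c3ccc(O[Si](C)(C)C(C)(C)C)c(O[Si](C)(C)C(C)(C)C)c3 | intermediate (not isolated)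
16 | (3S,3aS,6S,6aR)-6-[3,4-bis(TBSO)phenyl]-3-[4-(TBSO)-3,5-dimethoxyphenyl]-1-methoxytetrahydro-1H,3H-furo[3,4-c]furan (C1 epimers) | COc1cc([C@H]2OC(OC)[C@@H]3[C@H]2CO[C@@H]3c2ccc(O[Si](C)(C)C(C)(C)C)c(O[Si](C)(C)C(C)(C)C)c2)cc(OC)c1O[Si](C)(C)C(C)(C)C | intermediate
17 | (3S,3aS,6S,6aR)-6-[3,4-bis(TBSO)phenyl]-3-[4-(TBSO)-3,5-dimethoxyphenyl]tetrahydro-1H,3H-furo[3,4-c]furan-1-ol (C1 epimers) | COc1cc([C@H]2OC(O)[C@@H]3[C@H]2CO[C@@H]3c2ccc(O[Si](C)(C)C(C)(C)C)c(O[Si](C)(C)C(C)(C)C)c2)cc(OC)c1O[Si](C)(C)C(C)(C)C | intermediate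
18 | (3S,3aS,6S,6aR)-6-[3,4-bis(TBSO)phenyl]-3-[4-(TBSO)-3,5-dimethoxyphenyl]tetrahydro-1H,3H-furo[3,4-c]furan-1-one | COc1cc([C@H]2OC(=O)[C@@H]3[C@H]2CO[C@@H]3c2ccc(O[Si](C)(C)C(C)(C)C)c(O[Si](C)(C)C(C)(C)C)c2)cc(OC)c1O[Si](C)(C)C(C)(C)C | intermediate
19 | (3S,3aS,6S,6aR)-6-(3,4-dihydroxyphenyl)-3-(4-hydroxy-3,5-dimethoxyphenyl)tetrahydro-1H,3H-furo[3,4-c]furan-1-one | COc1cc([C@H]2OC(=O)[C@@H]3[C@H]2CO[C@@H]3c2ccc(O)c(O)c2)cc(OC)c1O | target

**Count and risks**
Total: 13 steps. Longest linear sequence: 11 steps (1–7, then 10–13); steps 8 and 9 form the side branch.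

Step 6 (Proposed new method). Possible failures: the Z vinyl diazo ester may cyclise to a pyrazole before the carbene forms, or enantiocontrol may be lost if a metal-free ylide-type zwitterion closes the ring. The fallback uses known chemistry, sets out from aldehyde 2 and comes back at alcohol 11. A MgCl2-catalysed anti-aldol reaction (MgCl2, Et3N, Me3SiCl, EtOAc, rt) of 2 with commercial (S)-4-benzyl-3-(pent-4-enoyl)oxazolidin-2-one should give the silylated anti adduct (4S)-4-benzyl-3-[(2R,3S)-2-allyl-3-Ar-3-(trimethylsilyloxy)propanoyl]oxazolidin-2-one F1. The (S) auxiliary is the one that the chelated Z-enolate model predicts for this sense. Methanolysis (CF3CO2H, MeOH) frees the anti aldol F2. Lemieux–Johnson cleavage of the allyl group (K2OsO4·2H2O cat., NaIO4, 2,6-lutidine, dioxane/H2O) gives an aldehyde that closes on the benzylic hydroxyl to the lactol F3. Dehydration (MsCl, Et3N, CH2Cl2) gives the cis-dihydrofuran imide F4, and LiBH4 (THF/MeOH, 0 °C) removes the auxiliary to give 11. In this fallback the C3–C3a bond comes from the aldol step.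

Step 10. Possible failures: closure to the exo aryl epimer at C6, or reversible ionisation at the benzylic carbon C2 of the dihydrofuran with loss of the cis relationship. The fallback is a diazo-lactone C–H insertion (known chemistry), from 11 and 13 back to 18. NaBH4 reduction of 13 gives the benzylic alcohol F5, and an Appel reaction (CBr4, PPh3) gives the bromide F6. Williamson etherification of 11 (NaH, THF, 0 °C) with F6 gives the ether F7. Oxidation of the cyclic enol ether with pyridinium chlorochromate (C5H5NH)(CrO3Cl) gives the cis lactone F8. Deacylative diazo transfer follows: LiN(SiMe3)2 and CF3CO2CH2CF3 (THF, −78 °C) give the α-trifluoroacetyl lactone F9, then 4-acetamidobenzenesulfonyl azide and Et3N (MeCN/H2O) give the α-diazo lactone F10. Rh2(OAc)4 (CH2Cl2, rt) should then insert 1,5 into the benzylic ether C–H, closing ring B cis-fused with the aryl group endo and giving 18 directly, so steps 11 and 12 fall away.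

Step 13. Possible failure: base-induced epimerisation at C3 through expulsion of the lactone carboxylate from a para-phenoxide (quinone methide pathway), or slow cleavage under the buffered conditions. The fallback, from 18 to 19, changes the approach to an in-flask exchange of protecting groups followed by neutral solvolysis. 18 is treated with n-Bu4NF in the presence of Ac2O (THF, 0 °C) so that each phenoxide is acetylated as it forms, giving the triacetate F11. Ammonium acetate in aqueous methanol (rt) then frees the three phenols without a basic medium and gives 19.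

Further compounds
F1 | step 6 | (4S)-4-benzyl-3-[(2R,3S)-2-allyl-3-Ar-3-(trimethylsilyloxy)propanoyl]oxazolidin-2-one | C=CC[C@@H](C(=O)N1[C@@H](Cc2ccccc2)COC1=O)[C@H](O[Si](C)(C)C)c3cc(OC)c(O[Si](C)(C)C(C)(C)C)c(OC)c3
F2 | step 6 | (4S)-4-benzyl-3-[(2R,3S)-2-allyl-3-Ar-3-hydroxypropanoyl]oxazolidin-2-one | C=CC[C@@H](C(=O)N1[C@@H](Cc2ccccc2)COC1=O)[C@H](O)c3cc(OC)c(O[Si](C)(C)C(C)(C)C)c(OC)c3
F3 | step 6 | (4S)-4-benzyl-3-{[(2S,3R)-2-Ar-5-hydroxytetrahydrofuran-3-yl]carbonyl}oxazolidin-2-one (C5 epimers) | OC1C[C@@H](C(=O)N2[C@@H](Cc3ccccc3)COC2=O)[C@H](O1)c4cc(OC)c(O[Si](C)(C)C(C)(C)C)c(OC)c4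
F4 | step 6 | (4S)-4-benzyl-3-{[(2S,3R)-2-Ar-2,3-dihydrofuran-3-yl]carbonyl}oxazolidin-2-one | O=C([C@@H]1C=CO[C@@H]1c2cc(OC)c(O[Si](C)(C)C(C)(C)C)c(OC)c2)N3[C@@H](Cc4ccccc4)COC3=O
F5 | step 10 | [3,4-bis(TBSO)phenyl]methanol | OCc1ccc(O[Si](C)(C)C(C)(C)C)c(O[Si](C)(C)C(C)(C)C)c1
F6 | step 10 | 4-(bromomethyl)-1,2-bis(TBSO)benzene | BrCc1ccc(O[Si](C)(C)C(C)(C)C)c(O[Si](C)(C)C(C)(C)C)c1
F7 | step 10 | (2S,3S)-3-{[3,4-bis(TBSO)benzyl]oxymethyl}-2-Ar-2,3-dihydrofuran | CC(C)(C)[Si](C)(C)Oc1ccc(COC[C@@H]2C=CO[C@@H]2c3cc(OC)c(O[Si](C)(C)C(C)(C)C)c(OC)c3)cc1O[Si](C)(C)C(C)(C)C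
F8 | step 10 | (4S,5S)-4-{[3,4-bis(TBSO)benzyl]oxymethyl}-5-Ar-dihydrofuran-2(3H)-one | O=C1C[C@@H](COCc2ccc(O[Si](C)(C)C(C)(C)C)c(O[Si](C)(C)C(C)(C)C)c2)[C@H](O1)c3cc(OC)c(O[Si](C)(C)C(C)(C)C)c(OC)c3
F9 | step 10 | (4S,5S)-4-{[3,4-bis(TBSO)benzyl]oxymethyl}-5-Ar-3-(trifluoroacetyl)dihydrofuran-2(3H)-one (C3 epimers) | O=C1C(C(=O)C(F)(F)F)[C@@H](COCc2ccc(O[Si](C)(C)C(C)(C)C)c(O[Si](C)(C)C(C)(C)C)c2)[C@H](O1)c3cc(OC)c(O[Si](C)(C)C(C)(C)C)c(OC)c3
F10 | step 10 | (4S,5S)-4-{[3,4-bis(TBSO)benzyl]oxymethyl}-5-Ar-3-diazodihydrofuran-2(3H)-one | O=C1C(=[N+]=[N-])[C@@H](COCc2ccc(O[Si](C)(C)C(C)(C)C)c(O[Si](C)(C)C(C)(C)C)c2)[C@H](O1)c3cc(OC)c(O[Si](C)(C)C(C)(C)C)c(OC)c3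
F11 | step 13 | (3S,3aS,6S,6aR)-6-(3,4-diacetoxyphenyl)-3-(4-acetoxy-3,5-dimethoxyphenyl)tetrahydro-1H,3H-furo[3,4-c]furan-1-one | COc1cc([C@H]2OC(=O)[C@@H]3[C@H]2CO[C@@H]3c2ccc(OC(C)=O)c(OC(C)=O)c2)cc(OC)c1OC(C)=O
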